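The flavanone half is disconnected at the aryl ether bond O1–C8a of ring C. The key step is an intramolecular SNAr: the (S)-C2 alkoxide of an open-chain aldol displaces fluoride from C8a, which lies ortho (through C4a) to the C4 ketone and meta to the C5 and C7 oxygens of ring A. One operation closes ring C without touching the C2–O bond and places O1 next to the biaryl carbon C8, so no 6-linked isomer can arise. The precursor is a 2-fluoro-4,6-bis(benzyloxy)phenyl β-hydroxy ketone that already carries the benzylated flavone on C3 of that ring, assembled by Suzuki coupling, Claisen–Schmidt condensation and copper-catalysed asymmetric β-borylation/oxidation.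

Key step: step 10

Assumption: the target SMILES fixes only C2 (S); the C8–C8'' biaryl axis, which has four ortho substituents, is left undefined, so compounds 11 to 16 are carried as mixtures of atropisomers about that axis and no step is asked to control it.

Step 1
Reactants: 1 apigenin
Product: 2 5,7-bis(benzyloxy)-2-[4-(benzyloxy)phenyl]-4H-chromen-4-one (tri-O-benzylapigenin)
Conditions: BnBr (4.5 equiv), K2CO3 (6 equiv), DMF, 80 °C
Reagents that add atoms: benzyl bromide BrCc1ccccc1
Why: Williamson etherification; excess reagent and heat should also alkylate the hydrogen-bonded 5-OH.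

Step 2
Reactants: 2 tri-O-benzylapigenin
Product: 3 5,7-bis(benzyloxy)-2-[4-(benzyloxy)phenyl]-8-iodo-4H-chromen-4-one
Conditions: NIS (1.1 equiv), TFA (0.3 equiv), CH2Cl2/MeCN, 0 °C to rt, dark
Reagents that add atoms: N-iodosuccinimide O=C1CCC(=O)N1I
Why: Electrophilic aromatic iodination; in fully O-alkylated 5,7-dioxygenated flavones C8 is expected to be the most nucleophilic carbon (C6 is favoured only when 5-OH is free), while C3 and ring B are deactivated by the pyranone.

Step 3
Reactants: 3 8-iodoflavone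
Product: 4 5,7-bis(benzyloxy)-2-[4-(benzyloxy)phenyl]-8-(4,4,5,5-tetramethyl-1,3,2-dioxaborolan-2-yl)-4H-chromen-4-one
Conditions: B2pin2 (1.5 equiv), PdCl2(dppf) (5 mol %), KOAc (3 equiv), 1,4-dioxane, 90 °C
Reagents that add atoms: bis(pinacolato)diboron CC1(C)OB(OC1(C)C)B1OC(C)(C)C(C)(C)O1
Why: Miyaura borylation of an aryl iodide; acetate as a weak base should suppress homocoupling of the product boronate.

Step 4
Reactants: 5 5-fluororesorcinol
Product: 6 1-(2-fluoro-4,6-dihydroxyphenyl)ethan-1-one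
Conditions: AcOH (1.2 equiv), BF3·OEt2, 90 °C; aq. NaOAc work-up
Reagents that add atoms: acetic acid CC(=O)O
Why: Friedel–Crafts (Nencki-type) C-acylation of a resorcinol; attack ortho to one hydroxyl and para to the other, not between them, as with resorcinol and orcinol, should place the acetyl group next to fluorine.

Step 5
Reactants: 6 1-(2-fluoro-4,6-dihydroxyphenyl)ethan-1-one
Product: 7 1-[2,4-bis(benzyloxy)-6-fluorophenyl]ethan-1-one
Conditions: BnBr (2.5 equiv), K2CO3 (4 equiv), DMF, 60 °C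
Reagents that add atoms: benzyl bromide BrCc1ccccc1
Why: Williamson etherification of both phenols; carbonate is too weak to enolise the methyl ketone.

Step 6
Reactants: 7 1-[2,4-bis(benzyloxy)-6-fluorophenyl]ethan-1-one
Product: 8 1-[4,6-bis(benzyloxy)-2-fluoro-3-iodophenyl]ethan-1-one
Conditions: NIS (1.05 equiv), TFA (cat.), MeCN, rt
Reagents that add atoms: N-iodosuccinimide O=C1CCC(=O)N1I
Why: Electrophilic aromatic iodination at the carbon para to one benzyloxy group and ortho to the other (between F and OBn); the alternative site between two benzyloxy groups is more hindered, as in halogenation of 5-substituted resorcinol diethers.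

Step 7
Reactants: 8 1-[4,6-bis(benzyloxy)-2-fluoro-3-iodophenyl]ethan-1-one; 9 4-(benzyloxy)benzaldehyde
Product: 10 (E)-1-[4,6-bis(benzyloxy)-2-fluoro-3-iodophenyl]-3-[4-(benzyloxy)phenyl]prop-2-en-1-one
Conditions: KOH (0.5 equiv, aq.), EtOH/THF, 0 °C to rt
Reagents that add atoms: none
Why: Claisen–Schmidt condensation; aldol addition and E1cB dehydration in protic base should give the conjugated (E)-chalcone, and the low temperature spares the aryl fluoride.

Step 8
Reactants: 4 flavone 8-boronate; 10 iodochalcone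
Product: 11 (E)-1-{4,6-bis(benzyloxy)-3-[5,7-bis(benzyloxy)-2-(4-benzyloxyphenyl)-4-oxo-4H-chromen-8-yl]-2-fluorophenyl}-3-[4-(benzyloxy)phenyl]prop-2-en-1-one
Conditions: Pd(OAc)2 (5 mol %), SPhos (10 mol %), K3PO4 (3 equiv), toluene/H2O (10:1), 90 °C
Reagents that add atoms: none
Why: Suzuki–Miyaura coupling; a bulky electron-rich biarylphosphine is the ligand class known to form tetra-ortho-substituted biaryls, and oxidative addition into the C–I bond flanked by F is fast.

Step 9
Reactants: 11 biaryl chalcone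
Product: 13 (3S)-1-{4,6-bis(benzyloxy)-3-[5,7-bis(benzyloxy)-2-(4-benzyloxyphenyl)-4-oxo-4H-chromen-8-yl]-2-fluorophenyl}-3-[4-(benzyloxy)phenyl]-3-hydroxypropan-1-one, via (S)-β-pinacolboryl ketone 12 (not isolated)
Conditions: CuCl (5 mol %), NaOtBu (10 mol %), (R)-1-[(S)-2-(diphenylphosphino)ferrocenyl]ethyldicyclohexylphosphine (6 mol %; its mirror image if a trial on the parent chalcone shows the opposite sense), B2pin2 (1.2 equiv), MeOH (2 equiv), THF, 0 °C to rt; then NaBO3·4H2O (5 equiv), THF/H2O, rt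
Reagents that add atoms: bis(pinacolato)diboron CC1(C)OB(OC1(C)C)B1OC(C)(C)C(C)(C)O1 (boron of 12); sodium perborate [Na+].[Na+].O[B-]1(O)OO[B-](O)(O)OO1 (oxygen of 13)
Why: Copper-catalysed asymmetric conjugate borylation, in which the chiral bisphosphine–copper boryl delivers boron to one face of C-β (catalyst control, expected to override the remote axis) to set the (S) centre, followed by perborate oxidation of C–B to C–O with retention; the chalcone enone should react far faster than the β,β-disubstituted flavone enone.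

Step 10
Reactants: 13 (S)-β-hydroxy ketone
Product: 15 (2S)-5,7-bis(benzyloxy)-2-[4-(benzyloxy)phenyl]-8-{5,7-bis(benzyloxy)-2-[4-(benzyloxy)phenyl]-4-oxo-4H-chromen-8-yl}-2,3-dihydro-4H-chromen-4-one, via potassium alkoxide 14 (not isolated)
Conditions: KHMDS (1.05 equiv), THF, −78 °C, then −20 °C; AcOH quench at −20 °C
Reagents that add atoms: none
Why: KHMDS deprotonates the C2 hydroxyl to alkoxide 14, which adds to C8a (ipso to fluorine) to give a Meisenheimer anion delocalised through C4a onto the C4 carbonyl oxygen, and loss of fluoride restores aromatic ring A. The closest known reaction type is the intramolecular SNAr O-arylation of 2'-fluoroaryl β-hydroxy ketones to chroman-4-ones. Ring C closes in the 6-exo-trig mode at an aromatic carbon, and closure pulls the otherwise twisted 2,6-disubstituted aryl ketone into the ring plane, where it can stabilise the adduct. No stereocentre is formed: the C2–O bond made in step 9 is not broken, so (S) is carried through with retention. Regioselectivity (O1 on the C8 side, not the C5 side) is secured because only C8a bears a leaving group, and the C5 and C7 benzyloxy groups sit meta to C8a where they do not oppose the addition. The step also needs cyclisation to outrun retro-aldol cleavage and E1cB dehydration of 14, which one equivalent of a non-nucleophilic base in an aprotic medium at low temperature and a cold acidic quench are chosen to favour.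

Step 11
Reactants: 15 hexa-O-benzyl biflavonoid
Product: 16 (2S)-5,7-dihydroxy-2-(4-hydroxyphenyl)-8-[5,7-dihydroxy-2-(4-hydroxyphenyl)-4-oxo-4H-chromen-8-yl]-2,3-dihydro-4H-chromen-4-one
Conditions: H2 (1 atm), 10% Pd/C, THF/MeOH, rt, stopped after uptake of six equivalents
Reagents that add atoms: none
Why: Hydrogenolysis of six benzyl ethers under neutral conditions, which should leave the C2 centre, the flavanone ketone and the flavone C2''=C3'' bond untouched.

Compound list
1 | apigenin, 5,7-dihydroxy-2-(4-hydroxyphenyl)-4H-chromen-4-one | O=c1cc(-c2ccc(O)cc2)oc2cc(O)cc(O)c12 | starting material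
2 | 5,7-bis(benzyloxy)-2-[4-(benzyloxy)phenyl]-4H-chromen-4-one | O=c1cc(-c2ccc(OCc3ccccc3)cc2)oc2cc(OCc3ccccc3)cc(OCc3ccccc3)c12 | intermediate
3 | 5,7-bis(benzyloxy)-2-[4-(benzyloxy)phenyl]-8-iodo-4H-chromen-4-one | O=c1cc(-c2ccc(OCc3ccccc3)cc2)oc2c(I)c(OCc3ccccc3)cc(OCc3ccccc3)c12 | intermediate
4 | 5,7-bis(benzyloxy)-2-[4-(benzyloxy)phenyl]-8-(4,4,5,5-tetramethyl-1,3,2-dioxaborolan-2-yl)-4H-chromen-4-one | O=c1cc(-c2ccc(OCc3ccccc3)cc2)oc2c(B3OC(C)(C)C(C)(C)O3)c(OCc3ccccc3)cc(OCc3ccccc3)c12 | intermediate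
5 | 5-fluororesorcinol (5-fluorobenzene-1,3-diol) | Oc1cc(O)cc(F)c1 | starting material
6 | 1-(2-fluoro-4,6-dihydroxyphenyl)ethan-1-one | CC(=O)c1c(O)cc(O)cc1F | intermediate
7 | 1-[2,4-bis(benzyloxy)-6-fluorophenyl]ethan-1-one | CC(=O)c1c(OCc2ccccc2)cc(OCc2ccccc2)cc1F | intermediate
8 | 1-[4,6-bis(benzyloxy)-2-fluoro-3-iodophenyl]ethan-1-one | CC(=O)c1c(OCc2ccccc2)cc(OCc2ccccc2)c(I)c1F | intermediate
9 | 4-(benzyloxy)benzaldehyde | O=Cc1ccc(OCc2ccccc2)cc1 | starting material
10 | (E)-1-[4,6-bis(benzyloxy)-2-fluoro-3-iodophenyl]-3-[4-(benzyloxy)phenyl]prop-2-en-1-one | O=C(/C=C/c1ccc(OCc2ccccc2)cc1)c1c(OCc2ccccc2)cc(OCc2ccccc2)c(I)c1F | intermediate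
11 | (E)-1-{4,6-bis(benzyloxy)-3-[5,7-bis(benzyloxy)-2-(4-benzyloxyphenyl)-4-oxo-4H-chromen-8-yl]-2-fluorophenyl}-3-[4-(benzyloxy)phenyl]prop-2-en-1-one | O=C(/C=C/c1ccc(OCc2ccccc2)cc1)c1c(OCc2ccccc2)cc(OCc2ccccc2)c(-c2c(OCc3ccccc3)cc(OCc3ccccc3)c3c(=O)cc(-c4ccc(OCc5ccccc5)cc4)oc23)c1F | intermediate
12 | (3S)-1-{4,6-bis(benzyloxy)-3-[5,7-bis(benzyloxy)-2-(4-benzyloxyphenyl)-4-oxo-4H-chromen-8-yl]-2-fluorophenyl}-3-[4-(benzyloxy)phenyl]-3-(4,4,5,5-tetramethyl-1,3,2-dioxaborolan-2-yl)propan-1-one | O=C(C[C@H](B1OC(C)(C)C(C)(C)O1)c1ccc(OCc2ccccc2)cc1)c1c(OCc2ccccc2)cc(OCc2ccccc2)c(-c2c(OCc3ccccc3)cc(OCc3ccccc3)c3c(=O)cc(-c4ccc(OCc5ccccc5)cc4)oc23)c1F | intermediate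
13 | (3S)-1-{4,6-bis(benzyloxy)-3-[5,7-bis(benzyloxy)-2-(4-benzyloxyphenyl)-4-oxo-4H-chromen-8-yl]-2-fluorophenyl}-3-[4-(benzyloxy)phenyl]-3-hydroxypropan-1-one | O=C(C[C@H](O)c1ccc(OCc2ccccc2)cc1)c1c(OCc2ccccc2)cc(OCc2ccccc2)c(-c2c(OCc3ccccc3)cc(OCc3ccccc3)c3c(=O)cc(-c4ccc(OCc5ccccc5)cc4)oc23)c1F | intermediate
14 | potassium (S)-alkoxide of 13 | O=C(C[C@H]([O-])c1ccc(OCc2ccccc2)cc1)c1c(OCc2ccccc2)cc(OCc2ccccc2)c(-c2c(OCc3ccccc3)cc(OCc3ccccc3)c3c(=O)cc(-c4ccc(OCc5ccccc5)cc4)oc23)c1F.[K+] | intermediate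
15 | (2S)-5,7-bis(benzyloxy)-2-[4-(benzyloxy)phenyl]-8-{5,7-bis(benzyloxy)-2-[4-(benzyloxy)phenyl]-4-oxo-4H-chromen-8-yl}-2,3-dihydro-4H-chromen-4-one | O=C1C[C@@H](c2ccc(OCc3ccccc3)cc2)Oc2c1c(OCc1ccccc1)cc(OCc1ccccc1)c2-c1c(OCc2ccccc2)cc(OCc2ccccc2)c2c(=O)cc(-c3ccc(OCc4ccccc4)cc3)oc12 | intermediate
16 | (2S)-5,7-dihydroxy-2-(4-hydroxyphenyl)-8-[5,7-dihydroxy-2-(4-hydroxyphenyl)-4-oxo-4H-chromen-8-yl]-2,3-dihydro-4H-chromen-4-one | O=C1C[C@@H](c2ccc(O)cc2)Oc2c1c(O)cc(O)c2-c1c(O)cc(O)c2c(=O)cc(-c3ccc(O)cc3)oc12 | target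

Total steps: 11. Longest linear sequence: 8 steps (steps 4, 5, 6, 7, 8, 9, 10, 11, from compound 5).

Steps most likely to fail

Step 10. The alkoxide may fragment by retro-aldol cleavage and recombine, which would erode the C2 configuration, or dehydrate by E1cB before it cyclises. The fallback sets out from 13 and comes back at 15. Anti-selective Evans–Saksena reduction of 13 (Me4NBH(OAc)3, MeCN/AcOH, −30 °C) should give the (1S,3S)-1,3-diol F1, which has no carbonyl and can neither fragment nor dehydrate. Its dialkoxide (KOtBu, THF/DMPU, 60 °C) should close ring C by alkoxide SNAr on the now unactivated fluoroarene, since only the C3 oxygen can reach C8a through a six-membered transition state, to give the (2S,4S)-flavan-4-ol F2. Dess–Martin periodinane oxidation of the C4 carbinol (NaHCO3, CH2Cl2, rt) then returns 15.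

Step 8. Transmetalation and reductive elimination may be too slow at a biaryl with four ortho substituents, so that protodeboronation of 4 takes over. The fallback sets out from 3 and comes back at 11. Zinc insertion into 3 (Zn dust, LiCl, THF, 50 °C) should give the arylzinc iodide F3, and Negishi coupling of it with 10 (Pd2(dba)3, RuPhos, THF, 60 °C) should give 11.

Step 9. Facial selectivity may be poor on the twisted 2,6-disubstituted aryl enone, or the copper boryl may also attack the flavone enone. The fallback sets out from 11 and comes back at 13. Juliá–Colonna epoxidation (poly-D-leucine, urea–H2O2, DBU, THF, rt; catalyst hand to be confirmed on the parent chalcone) should give the (2S,3R)-epoxy ketone F4. Reductive cleavage of its Cα–O bond with SmI2 (THF/MeOH, −90 °C) leaves the Cβ–O bond and its configuration intact and should give 13.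

Further compounds
F1 | step 10 | (1S,3S)-1-{4,6-bis(benzyloxy)-3-[5,7-bis(benzyloxy)-2-(4-benzyloxyphenyl)-4-oxo-4H-chromen-8-yl]-2-fluorophenyl}-3-[4-(benzyloxy)phenyl]propane-1,3-diol | O[C@@H](C[C@H](O)c1ccc(OCc2ccccc2)cc1)c1c(OCc2ccccc2)cc(OCc2ccccc2)c(-c2c(OCc3ccccc3)cc(OCc3ccccc3)c3c(=O)cc(-c4ccc(OCc5ccccc5)cc4)oc23)c1F
F2 | step 10 | (2S,4S)-5,7-bis(benzyloxy)-2-[4-(benzyloxy)phenyl]-8-{5,7-bis(benzyloxy)-2-[4-(benzyloxy)phenyl]-4-oxo-4H-chromen-8-yl}chroman-4-ol | O[C@H]1C[C@@H](c2ccc(OCc3ccccc3)cc2)Oc2c1c(OCc1ccccc1)cc(OCc1ccccc1)c2-c1c(OCc2ccccc2)cc(OCc2ccccc2)c2c(=O)cc(-c3ccc(OCc4ccccc4)cc3)oc12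
F3 | step 8 | {5,7-bis(benzyloxy)-2-[4-(benzyloxy)phenyl]-4-oxo-4H-chromen-8-yl}zinc iodide | O=c1cc(-c2ccc(OCc3ccccc3)cc2)oc2c([Zn]I)c(OCc3ccccc3)cc(OCc3ccccc3)c12
F4 | step 9 | {4,6-bis(benzyloxy)-3-[5,7-bis(benzyloxy)-2-(4-benzyloxyphenyl)-4-oxo-4H-chromen-8-yl]-2-fluorophenyl}{(2S,3R)-3-[4-(benzyloxy)phenyl]oxiran-2-yl}methanone | O=C([C@H]1O[C@@H]1c1ccc(OCc2ccccc2)cc1)c1c(OCc2ccccc2)cc(OCc2ccccc2)c(-c2c(OCc3ccccc3)cc(OCc3ccccc3)c3c(=O)cc(-c4ccc(OCc5ccccc5)cc4)oc23)c1F
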